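**Strategy**

The lower flavan-3,4-diol is cut across ring C at O1–C2 and C3–C4. Its carbinol C4 and ether oxygen O1 sit on adjacent carbons (C4a, C8a) of ring A, so O1–C8a–C4a–C4 is a salicylaldehyde in disguise and C2–C3 an (E)-β-formyloxystyrene. A chiral-acid-catalysed, silyl-relay oxa-[4+2] annulation of a 2-silyloxybenzaldehyde with this enol formate forges both bonds and the C2, C3 and C4 stereocentres at once and leaves C4 as a silyl ether. The precursor is the complete upper fisetinidol unit bearing at C4 (4β, enforced by a 3-O/7-O silylene tether in a Friedel–Crafts closure) the 2,4-dioxygenated benzaldehyde that becomes ring A. The same annulation first builds the upper unit.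

Key step: step 9

**Remarks and assumptions**

- The SMILES is read as fisetinidol-(4β→6)-(+)-mollisacacidin: upper unit (2R,3S,4S), 2,3-trans-3,4-cis; lower unit (2R,3S,4R), 2,3-trans-3,4-trans.
- Assumption: the (R)-configured N-triflyl phosphoramide is written as the antipode that leads to the (2R)-aryl series. The sense is read off in step 5 (both units need the same sense); the (S)-catalyst is used in steps 5 and 9 if it is opposite.
- CIP descriptors at C3/C4 of silylated intermediates differ from those of the target only through substituent priorities; the geometry is that of the SMILES.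
- Abbreviations: TBS = tert-butyldimethylsilyl; (R)-TRIP-NHTf = (R)-3,3′-bis(2,4,6-triisopropylphenyl)-1,1′-binaphthalene-2,2′-diyl N-triflylphosphoramide; CSA = camphor-10-sulfonic acid; DTBMP = 2,6-di-tert-butyl-4-methylpyridine; TMSOTf = trimethylsilyl triflate; TBAF = tetrabutylammonium fluoride; DMDO = dimethyldioxirane.

**Route**

Step 1
Reactants: 1 3,4-dihydroxybenzaldehyde
Product: 2 3,4-bis(tert-butyldimethylsilyloxy)benzaldehyde
Conditions: TBSCl (2.4 equiv), imidazole, DMF, 23 °C
Reagents that add atoms: tert-butyldimethylsilyl chloride CC(C)(C)[Si](C)(C)Cl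
Why: Imidazole-promoted silylation of both catechol hydroxyls; no stereocentre is involved.

Step 2
Reactants: 2 3,4-bis(tert-butyldimethylsilyloxy)benzaldehyde
Product: 3 (E)-3-[3,4-bis(tert-butyldimethylsilyloxy)phenyl]prop-2-enal
Conditions: Ph3P=CHCHO (1.1 equiv), toluene, 80 °C
Reagents that add atoms: (triphenylphosphoranylidene)acetaldehyde O=CC=P(c1ccccc1)(c1ccccc1)c1ccccc1
Why: Wittig olefination with a stabilised ylide should give the E-enal.

Step 3
Reactants: 3 (E)-3-[3,4-bis(tert-butyldimethylsilyloxy)phenyl]prop-2-enal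
Product: 4 (E)-2-[3,4-bis(tert-butyldimethylsilyloxy)phenyl]ethenyl formate
Conditions: 30% aq H2O2, bis(2-nitrophenyl) diselenide (5 mol %), CH2Cl2, 23 °C
Reagents that add atoms: hydrogen peroxide OO
Why: Baeyer–Villiger oxidation of an α,β-unsaturated aldehyde by an areneperoxyseleninic acid, in which the alkenyl group migrates with retention of the E geometry to give the enol formate.

Step 4
Reactants: 5 2,4-dihydroxybenzaldehyde
Product: 6 2,4-bis(tert-butyldimethylsilyloxy)benzaldehyde
Conditions: TBSCl (2.6 equiv), imidazole, DMF, 40 °C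
Reagents that add atoms: tert-butyldimethylsilyl chloride CC(C)(C)[Si](C)(C)Cl
Why: Exhaustive silylation, forcing enough to cap the chelated 2-hydroxyl as well.

Step 5
Reactants: 6 2,4-bis(tert-butyldimethylsilyloxy)benzaldehyde; 4 (E)-2-[3,4-bis(tert-butyldimethylsilyloxy)phenyl]ethenyl formate
Product: 7 (2R,3R,4R)-4,7-bis(tert-butyldimethylsilyloxy)-2-[3,4-bis(tert-butyldimethylsilyloxy)phenyl]chroman-3-yl formate (2,3-trans-3,4-trans)
Conditions: 4 (1.5 equiv), (R)-TRIP-NHTf (5 mol %), toluene, −40 °C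
Reagents that add atoms: none
Why: Proposed new method: the same silyl-relay oxa-[4+2] annulation as in step 9 on the simplest aldehyde — the acid-activated aldehyde (an O-silylated α-silyloxy ortho-quinone methide cation) is attacked at C4 by the formyloxy-bearing carbon of the aryl-polarised E-enol formate and the ortho silyl ether oxygen closes on the benzylic cation at C2 with transfer of TBS to O4, the chiral phosphoramide anion fixing the face at C4, the aryl-endo approach the 3,4-trans and the E-alkene the 2,3-trans relationship; closest known reaction type: acid-catalysed hetero-Diels–Alder reaction of ortho-quinone methides with styrenes under chiral N-triflyl phosphoramide catalysis.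

Step 6
Reactants: 7 the 3-formate from step 5
Product: 8 (2R,3S,4R)-7-(tert-butyldimethylsilyloxy)-2-[3,4-bis(tert-butyldimethylsilyloxy)phenyl]-4-methoxychroman-3-ol (3,4-trans epimer drawn; C4 is erased in step 8)
Conditions: CSA (10 mol %), MeOH/CH2Cl2 1:1, 0 → 23 °C
Reagents that add atoms: methanol CO
Why: Acid-catalysed methanolysis should transesterify the formate and exchange the ionisable benzylic 4-silyloxy group for methoxy (SN1 solvolysis), while aryl silyl ethers and C2/C3 are untouched.

Step 7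
Reactants: 8 the 4-methoxyflavan-3-ol; 5 2,4-dihydroxybenzaldehyde
Product: 11 3-O-{[4-formyl-3-(tert-butyldimethylsilyloxy)phenoxy]diisopropylsilyl} ether of 8, via chlorosilane 9 (not isolated), via phenol 10 (not isolated)
Conditions: iPr2SiCl2 (2 equiv), imidazole, CH2Cl2, 0 °C, then evaporate; 5 (1.2 equiv), imidazole, DMF, 0 → 23 °C; TBSCl, 40 °C
Reagents that add atoms: dichlorodiisopropylsilane CC(C)[Si](Cl)(Cl)C(C)C; tert-butyldimethylsilyl chloride CC(C)(C)[Si](C)(C)Cl
Why: Sequential silyl ether formation (temporary silicon connection): the secondary alcohol takes one chloride, the non-chelated 4-hydroxyl of 5 the second, and the chelated 2-hydroxyl is then capped.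

Step 8
Reactants: 11 the silicon-tethered aldehyde
Product: 12 (2R,3S,4R)-configured 4β-aryl flavan in which O3 and the aryl oxygen ortho to the new bond are bridged by Si(iPr)2 (cis-fused seven-membered siloxane); the aryl ring carries CHO and an ortho OTBS group
Conditions: TMSOTf (1.5 equiv), DTBMP (2 equiv), CH2Cl2 (0.003 M), −60 → −20 °C
Reagents that add atoms: none
Why: Lewis acid ionisation of the 4-methoxyflavan to its C4 benzylic cation and intramolecular Friedel–Crafts alkylation at the arene carbon ortho to the tether oxygen and para to the silyloxy group closes a seven-membered ring; the three-atom O–Si–O tether cannot span the trans-diaxial trajectory that normally gives 4α products, so the C4–aryl bond should form syn to O3 (4β, 3,4-cis).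

Step 9
Reactants: 12 the 2-silyloxybenzaldehyde carrying the upper unit; 4 (E)-2-[3,4-bis(tert-butyldimethylsilyloxy)phenyl]ethenyl formate
Product: 13 fully silylated biflavanoid, upper unit (2R,3S,4R), lower unit (2R,3R,4R) with 2,3-trans-3,4-trans ring C, 3-formate and 4-OTBS
Conditions: 4 (2 equiv), (R)-TRIP-NHTf (10 mol %), toluene, −40 °C
Reagents that add atoms: none
Why: Proposed new method: the acid (after the first turnover its N-silyl form) activates the aldehyde of 12 as a benzylic silyloxocarbenium ion, i.e. an O-silylated α-silyloxy ortho-quinone methide, whose C4 is attacked by the formyloxy-bearing carbon of 4 while the ortho aryl silyl ether oxygen closes onto the developing 3,4-bis(silyloxy)benzyl cation at C2 and releases its TBS group to the catalyst, so that silicon is relayed from O1 to O4. The closest known reaction types are the acid-catalysed inverse-demand hetero-Diels–Alder reactions of ortho-quinone methides (also α-alkoxy ones made from salicylaldehydes) with styrenes to 2-arylchromans, run enantioselectively with chiral N-triflyl phosphoramides, and silyl-transfer Mukaiyama/Prins-type additions to aromatic aldehydes. Ring C of the lower unit closes as a formal oxa-[4+2] cycloaddition (stepwise limit: Prins-type C3–C4 bond formation, then six-membered O1–C2 closure on the benzylic cation). C4 is set by the chiral phosphoramide anion shielding one face of the oxocarbenium ion, C3 by the compact aryl-endo approach to the rotamer with the carbonyl oxygen anti to the ortho silyloxy group (2,4-cis, hence 3,4-trans), and C2 by the E geometry of 4 or, in the stepwise limit, by chair closure with the aryl group equatorial (2,3-trans). The step needs regioselectivity (C3, not C2, as the nucleophilic carbon), secured by the para-silyloxyphenyl donor against the weakly donating formyloxy group, and chemoselectivity among seven silyl ethers, secured because only the oxygen ortho to the formyl group can close a six-membered ring. The stereocentres of the upper unit lie beyond C6 of ring A and should not compete with catalyst control.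

Step 10
Reactants: 13 the 3-formate from step 9
Product: 14 the corresponding lower-unit 3-alcohol (all silyl groups retained)
Conditions: iBu2AlH (3 equiv), CH2Cl2, −78 °C; aq potassium sodium tartrate
Reagents that add atoms: none
Why: Reductive cleavage of the formate ester at low temperature should leave silyl ethers and all stereocentres untouched.

Step 11
Reactants: 14 the silylated biflavanoid alcohol
Product: 15 fisetinidol-(4β→6)-(+)-mollisacacidin (target)
Conditions: TBAF/AcOH 1:1 (12 equiv), THF, 0 → 23 °C, argon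
Reagents that add atoms: none
Why: Buffered fluoride desilylation should cleave the six aryl TBS ethers, the benzylic TBS ether and the silylene at Si–O (retention at every carbon) without ionising the C4 carbinol.

**Compound list**

1 | 3,4-dihydroxybenzaldehyde | O=Cc1ccc(O)c(O)c1 | starting material
2 | 3,4-bis(tert-butyldimethylsilyloxy)benzaldehyde | O=Cc1ccc(O[Si](C)(C)C(C)(C)C)c(O[Si](C)(C)C(C)(C)C)c1 | intermediate
3 | (E)-3-[3,4-bis(tert-butyldimethylsilyloxy)phenyl]prop-2-enal | O=C/C=C/c1ccc(O[Si](C)(C)C(C)(C)C)c(O[Si](C)(C)C(C)(C)C)c1 | intermediate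
4 | (E)-2-[3,4-bis(tert-butyldimethylsilyloxy)phenyl]ethenyl formate | O=CO/C=C/c1ccc(O[Si](C)(C)C(C)(C)C)c(O[Si](C)(C)C(C)(C)C)c1 | intermediate
5 | 2,4-dihydroxybenzaldehyde | O=Cc1ccc(O)cc1O | starting material
6 | 2,4-bis(tert-butyldimethylsilyloxy)benzaldehyde | O=Cc1ccc(O[Si](C)(C)C(C)(C)C)cc1O[Si](C)(C)C(C)(C)C | intermediate
7 | (2R,3R,4R)-4,7-bis(TBSO)-2-[3,4-bis(TBSO)phenyl]chroman-3-yl formate | CC(C)(C)[Si](C)(C)Oc1ccc2c(c1)O[C@H](c1ccc(O[Si](C)(C)C(C)(C)C)c(O[Si](C)(C)C(C)(C)C)c1)[C@@H](OC=O)[C@@H]2O[Si](C)(C)C(C)(C)C | intermediate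
8 | (2R,3S,4R)-7-(TBSO)-2-[3,4-bis(TBSO)phenyl]-4-methoxychroman-3-ol | CC(C)(C)[Si](C)(C)Oc1ccc2c(c1)O[C@H](c1ccc(O[Si](C)(C)C(C)(C)C)c(O[Si](C)(C)C(C)(C)C)c1)[C@@H](O)[C@@H]2OC | intermediate
9 | 3-O-(chlorodiisopropylsilyl) ether of 8 (not isolated) | CC(C)(C)[Si](C)(C)Oc1ccc2c(c1)O[C@H](c1ccc(O[Si](C)(C)C(C)(C)C)c(O[Si](C)(C)C(C)(C)C)c1)[C@@H](O[Si](Cl)(C(C)C)C(C)C)[C@@H]2OC | intermediate
10 | 3-O-[(4-formyl-3-hydroxyphenoxy)diisopropylsilyl] ether of 8 (not isolated) | CC(C)(C)[Si](C)(C)Oc1ccc2c(c1)O[C@H](c1ccc(O[Si](C)(C)C(C)(C)C)c(O[Si](C)(C)C(C)(C)C)c1)[C@@H](O[Si](C(C)C)(C(C)C)Oc1ccc(C=O)c(O)c1)[C@@H]2OC | intermediate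
11 | 3-O-{[4-formyl-3-(TBSO)phenoxy]diisopropylsilyl} ether of 8 | CC(C)(C)[Si](C)(C)Oc1ccc2c(c1)O[C@H](c1ccc(O[Si](C)(C)C(C)(C)C)c(O[Si](C)(C)C(C)(C)C)c1)[C@@H](O[Si](C(C)C)(C(C)C)Oc1ccc(C=O)c(O[Si](C)(C)C(C)(C)C)c1)[C@@H]2OC | intermediate
12 | silylene-bridged 4β-(5-formyl-4-TBSO-2-oxyphenyl)fisetinidol tris-TBS ether (2R,3S,4R) | CC(C)(C)[Si](C)(C)Oc1ccc2c(c1)O[C@H](c1ccc(O[Si](C)(C)C(C)(C)C)c(O[Si](C)(C)C(C)(C)C)c1)[C@@H](O[Si]3(C(C)C)C(C)C)[C@H]2c1cc(C=O)c(O[Si](C)(C)C(C)(C)C)cc1O3 | intermediate
13 | silylene-bridged biflavanoid, lower unit 3-formate 4-OTBS (upper 2R,3S,4R; lower 2R,3R,4R) | CC(C)(C)[Si](C)(C)Oc1ccc2c(c1)O[C@H](c1ccc(O[Si](C)(C)C(C)(C)C)c(O[Si](C)(C)C(C)(C)C)c1)[C@@H](O[Si]3(C(C)C)C(C)C)[C@H]2c1cc2c(cc1O3)O[C@H](c1ccc(O[Si](C)(C)C(C)(C)C)c(O[Si](C)(C)C(C)(C)C)c1)[C@@H](OC=O)[C@@H]2O[Si](C)(C)C(C)(C)C | intermediate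
14 | silylene-bridged biflavanoid, lower unit 3-OH 4-OTBS | CC(C)(C)[Si](C)(C)Oc1ccc2c(c1)O[C@H](c1ccc(O[Si](C)(C)C(C)(C)C)c(O[Si](C)(C)C(C)(C)C)c1)[C@@H](O[Si]3(C(C)C)C(C)C)[C@H]2c1cc2c(cc1O3)O[C@H](c1ccc(O[Si](C)(C)C(C)(C)C)c(O[Si](C)(C)C(C)(C)C)c1)[C@@H](O)[C@@H]2O[Si](C)(C)C(C)(C)C | intermediate
15 | fisetinidol-(4β→6)-(+)-mollisacacidin, upper (2R,3S,4S), lower (2R,3S,4R) | Oc1ccc2c(c1)O[C@H](c1ccc(O)c(O)c1)[C@@H](O)[C@H]2c1cc2c(cc1O)O[C@H](c1ccc(O)c(O)c1)[C@@H](O)[C@@H]2O | target

**Step count and risks**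

Total: 11 steps. Longest linear sequence: 10 steps (1 → 2 → 3 → 4, then steps 5 to 11).

Most likely to fail:

1. Step 9 (proposed new method). What may go wrong: addition of the alkene through the wrong carbon; insufficient facial control by the chiral ion pair next to the bulky upper unit; or ring closure by the aryl silyl ether lagging behind oligomerisation of the enol formate or ionisation of the product at C4. The fallback uses known chemistry, sets out from 10 (isolated by leaving out the last TBSCl charge of step 7) and comes back at 15. Cyclisation of 10 under the step 8 conditions should give the phenolic aldehyde F1. An asymmetric domino oxa-Michael/aldol condensation of this salicylaldehyde with enal 3 (the suitable enantiomer of α,α-diphenylprolinol trimethylsilyl ether, 2-nitrobenzoic acid, toluene) again closes O1–C2 and C3–C4 in one operation and should give the 2H-chromene-3-carbaldehyde F2. Tsuji–Wilkinson decarbonylation (RhCl(PPh3)3, toluene, reflux) should give the flav-3-ene F3. DMDO should epoxidise anti to the 2-aryl group, and opening of the labile benzylic epoxide at C4 by water with inversion should give the 2,3-trans-3,4-trans diol F4. The step 11 conditions then lead to 15.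

2. Step 5 (proposed new method). What may go wrong: the same processes as in step 9, and in addition erosion of enantiopurity at C2/C3 through incomplete 3,4-diastereocontrol, because C4 is erased later. The fallback uses known chemistry, sets out from 5 and 3 and comes back at 8. Selective silylation of the non-chelated 4-hydroxyl of 5 (TBSCl, 1 equiv, imidazole, CH2Cl2, 0 °C) gives 2-hydroxy-4-(tert-butyldimethylsilyloxy)benzaldehyde F5. The same organocatalytic oxa-Michael/aldol condensation with 3 should give the (R)-2-aryl-2H-chromene-3-carbaldehyde F6, and decarbonylation with RhCl(PPh3)3 the flav-3-ene F7. DMDO epoxidation anti to the aryl group followed by methanolysis of the epoxide at C4 leads to 8.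

3. Step 8. What may go wrong: the formyl group lowers the nucleophilicity of the tethered arene, so the C4 cation may decay by proton loss or intermolecular attack before the seven-membered ring closes. The fallback masks the aldehyde so that the arene is no longer deactivated; it sets out from 8 (via 9) and 5 and comes back at 12. Thioacetalisation of 5 (propane-1,3-dithiol, BF3·OEt2) gives 4-(1,3-dithian-2-yl)benzene-1,3-diol F8. Its unhindered 4-hydroxyl is joined to chlorosilane 9 and the 2-hydroxyl capped with TBSCl to give the tethered dithiane F9. TMSOTf/DTBMP cyclisation should then give the 4β-linked cyclic siloxane F10. Alkylative hydrolysis of the dithiane (MeI, CaCO3, aqueous MeCN) leads to 12.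

**Further compounds**

F1 | step 9 | silylene-bridged 4β-(5-formyl-4-hydroxy-2-oxyphenyl)fisetinidol tris-TBS ether (free phenol analogue of 12) | CC(C)(C)[Si](C)(C)Oc1ccc2c(c1)O[C@H](c1ccc(O[Si](C)(C)C(C)(C)C)c(O[Si](C)(C)C(C)(C)C)c1)[C@@H](O[Si]3(C(C)C)C(C)C)[C@H]2c1cc(C=O)c(O)cc1O3
F2 | step 9 | silylene-bridged biflavanoid with lower unit as (2R)-2-aryl-2H-chromene-3-carbaldehyde | CC(C)(C)[Si](C)(C)Oc1ccc2c(c1)O[C@H](c1ccc(O[Si](C)(C)C(C)(C)C)c(O[Si](C)(C)C(C)(C)C)c1)[C@@H](O[Si]3(C(C)C)C(C)C)[C@H]2c1cc2c(cc1O3)O[C@H](c1ccc(O[Si](C)(C)C(C)(C)C)c(O[Si](C)(C)C(C)(C)C)c1)C(C=O)=C2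
F3 | step 9 | silylene-bridged biflavanoid with lower unit as flav-3-ene | CC(C)(C)[Si](C)(C)Oc1ccc2c(c1)O[C@H](c1ccc(O[Si](C)(C)C(C)(C)C)c(O[Si](C)(C)C(C)(C)C)c1)[C@@H](O[Si]3(C(C)C)C(C)C)[C@H]2c1cc2c(cc1O3)O[C@H](c1ccc(O[Si](C)(C)C(C)(C)C)c(O[Si](C)(C)C(C)(C)C)c1)C=C2
F4 | step 9 | silylene-bridged biflavanoid with free lower (2R,3S,4R)-3,4-diol | CC(C)(C)[Si](C)(C)Oc1ccc2c(c1)O[C@H](c1ccc(O[Si](C)(C)C(C)(C)C)c(O[Si](C)(C)C(C)(C)C)c1)[C@@H](O[Si]3(C(C)C)C(C)C)[C@H]2c1cc2c(cc1O3)O[C@H](c1ccc(O[Si](C)(C)C(C)(C)C)c(O[Si](C)(C)C(C)(C)C)c1)[C@@H](O)[C@@H]2O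
F5 | step 5 | 2-hydroxy-4-(tert-butyldimethylsilyloxy)benzaldehyde | O=Cc1ccc(O[Si](C)(C)C(C)(C)C)cc1O
F6 | step 5 | (R)-7-(TBSO)-2-[3,4-bis(TBSO)phenyl]-2H-chromene-3-carbaldehyde | CC(C)(C)[Si](C)(C)Oc1ccc2c(c1)O[C@H](c1ccc(O[Si](C)(C)C(C)(C)C)c(O[Si](C)(C)C(C)(C)C)c1)C(C=O)=C2
F7 | step 5 | 7-(TBSO)-2-[3,4-bis(TBSO)phenyl]-2H-chromene (aryl α, (S) by CIP) | CC(C)(C)[Si](C)(C)Oc1ccc2c(c1)O[C@H](c1ccc(O[Si](C)(C)C(C)(C)C)c(O[Si](C)(C)C(C)(C)C)c1)C=C2
F8 | step 8 | 4-(1,3-dithian-2-yl)benzene-1,3-diol | Oc1ccc(C2SCCCS2)c(O)c1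
F9 | step 8 | 3-O-{[4-(1,3-dithian-2-yl)-3-(TBSO)phenoxy]diisopropylsilyl} ether of 8 | CC(C)(C)[Si](C)(C)Oc1ccc2c(c1)O[C@H](c1ccc(O[Si](C)(C)C(C)(C)C)c(O[Si](C)(C)C(C)(C)C)c1)[C@@H](O[Si](C(C)C)(C(C)C)Oc1ccc(C3SCCCS3)c(O[Si](C)(C)C(C)(C)C)c1)[C@@H]2OC
F10 | step 8 | dithiane-masked analogue of 12 | CC(C)(C)[Si](C)(C)Oc1ccc2c(c1)O[C@H](c1ccc(O[Si](C)(C)C(C)(C)C)c(O[Si](C)(C)C(C)(C)C)c1)[C@@H](O[Si]3(C(C)C)C(C)C)[C@H]2c1cc(C4SCCCS4)c(O[Si](C)(C)C(C)(C)C)cc1O3
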